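**Plan**

- Retrosynthesis: the acetates come off last. Ring B is opened at C6–C7, as a C7 vinyl radical adding to an exocyclic C5=C6 methylene on ring A. The bromoalkene is traced to a C8 acid, and C9–C10 is cut as an Ireland–Claisen retron into a ring-A allylic alcohol and a C8–C15 side-chain acid.
- Forward: fragment A (from actinol, 4 steps) and fragment B (from hex-1-en-5-yne, 4 steps) are joined as an ester. The [3,3] shift links them at quaternary C10 and moves the ring alkene to C5=C6. Then acid → methyl ketone → bromoalkene, C2 oxidised, ring B closed, C2 reduced, desilylation, acetylation.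
- Enabling feature: C5 is an sp2 carbon between the quaternary C4 and C10, so a C7 radical on the C9 arm can only bond to C6 (6-endo). Because the vinyl radical inverts, an E/Z mixture of the bromoalkene converges on one ring.
- Stereochemistry: C2 of actinol directs the Claisen to the opposite ring face (C10). The chair transition state of the Z-ketene acetal sets C9. Hydrogen transfer anti to the C10 methyl sets C5. Hydride delivery anti to the two axial methyls resets C2. Syn-carboalumination fixes 13E.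

Key step: step 14

Remark: labdane numbering is used for all locants (ring A = C1–C5, C10; ring B = C5–C10; C17 on C8; C11–C16 side chain); (4R,6R)-4-hydroxy-2,2,6-trimethylcyclohexanone (actinol) is taken as a purchasable chiral-pool ketone.

**Route**

Step 1
Reactants: 1 (4R,6R)-4-hydroxy-2,2,6-trimethylcyclohexan-1-one
Product: 2 (4R,6R)-2,2,6-trimethyl-4-(triethylsilyloxy)cyclohexan-1-one
Conditions: Et3SiCl, imidazole, DMF, 0 °C → rt
Reagents that add atoms: chlorotriethylsilane, CC[Si](Cl)(CC)CC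
Why: Standard silyl ether formation on the secondary alcohol; the triethylsilyl group should survive the basic and reductive steps and is later removed by weak acid beside the diphenylsilyl ether.

Step 2
Reactants: 2 (4R,6R)-2,2,6-trimethyl-4-(triethylsilyloxy)cyclohexan-1-one
Product: 4 (4R)-2,6,6-trimethyl-4-(triethylsilyloxy)cyclohex-1-en-1-yl trifluoromethanesulfonate, via lithium enolate 3 (not isolated)
Conditions: LiN(i-Pr)2, THF, −78 °C; PhNTf2, −78 °C → rt; aq. NH4Cl
Reagents that add atoms: N-phenylbis(trifluoromethanesulfonimide), O=S(=O)(N(c1ccccc1)S(=O)(=O)C(F)(F)F)C(F)(F)F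
Why: The ketone can enolise only toward the methyl-bearing carbon, so enolate O-triflation (enol triflate formation) should give the single tetrasubstituted enol triflate without touching the silyloxy stereocentre.

Step 3
Reactants: 4 (4R)-2,6,6-trimethyl-4-(triethylsilyloxy)cyclohex-1-en-1-yl trifluoromethanesulfonate
Product: 5 methyl (4R)-2,6,6-trimethyl-4-(triethylsilyloxy)cyclohex-1-ene-1-carboxylate
Conditions: Pd(OAc)2 (5 mol %), PPh3 (10 mol %), CO (1 atm), MeOH, Et3N, DMF, 60 °C
Reagents that add atoms: carbon monoxide, [C-]#[O+]; methanol, CO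
Why: Palladium-catalysed alkoxycarbonylation of an enol triflate installs the carbon that becomes C6.

Step 4
Reactants: 5 methyl (4R)-2,6,6-trimethyl-4-(triethylsilyloxy)cyclohex-1-ene-1-carboxylate
Product: 6 [(4R)-2,6,6-trimethyl-4-(triethylsilyloxy)cyclohex-1-en-1-yl]methanol (fragment A)
Conditions: i-Bu2AlH (2.5 equiv), CH2Cl2, −78 → 0 °C
Reagents that add atoms: none
Why: 1,2-Reduction of the conjugated ester with an aluminium hydride should give the allylic alcohol needed for the sigmatropic step.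

Step 5
Reactants: 7 hex-1-en-5-yne
Product: 10 (2E)-3-methylhepta-2,6-dien-1-ol, via alkenylalane 8 (not isolated), via lithium alkenylalanate 9 (not isolated)
Conditions: Me3Al (2 equiv), Cp2ZrCl2 (0.2 equiv), CH2Cl2, 0 °C → rt; n-BuLi, THF, −78 °C; (CH2O)n, → rt
Reagents that add atoms: trimethylaluminium, C[Al](C)C; formaldehyde (from paraformaldehyde), C=O
Why: Negishi carboalumination adds methyl and aluminium syn across the terminal alkyne only (the monosubstituted alkene is inert), and hydroxymethylation of the alanate proceeds with retention, which fixes the 13E geometry.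

Step 6
Reactants: 10 (2E)-3-methylhepta-2,6-dien-1-ol
Product: 11 tert-butyl{[(2E)-3-methylhepta-2,6-dien-1-yl]oxy}diphenylsilane
Conditions: t-BuPh2SiCl, imidazole, DMF, rt
Reagents that add atoms: tert-butyl(chloro)diphenylsilane, CC(C)(C)[Si](Cl)(c1ccccc1)c1ccccc1
Why: Silylation of the primary allylic alcohol gives an ether that should survive amide bases, methyllithium, ylide, weak acid and radical conditions.

Step 7
Reactants: 11 tert-butyl{[(2E)-3-methylhepta-2,6-dien-1-yl]oxy}diphenylsilane
Product: 13 (5E)-7-(tert-butyldiphenylsilyloxy)-5-methylhept-5-en-1-ol, via B-alkyl borabicyclononane 12 (not isolated)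
Conditions: 9-BBN, THF, 0 °C → rt; NaOH, H2O2, 0 °C
Reagents that add atoms: hydrogen peroxide, OO
Why: Brown hydroboration–oxidation with 9-BBN is anti-Markovnikov and should select the terminal monosubstituted alkene over the trisubstituted one.

Step 8
Reactants: 13 (5E)-7-(tert-butyldiphenylsilyloxy)-5-methylhept-5-en-1-ol
Product: 14 (5E)-7-(tert-butyldiphenylsilyloxy)-5-methylhept-5-enoic acid (fragment B)
Conditions: TEMPO (0.2 equiv), PhI(OAc)2 (2.2 equiv), MeCN/H2O, rt
Reagents that add atoms: water, O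
Why: Nitroxyl-catalysed oxidation takes the primary alcohol to the acid through the aldehyde hydrate and should leave the alkene and the silyl ether alone.

Step 9
Reactants: 6 [(4R)-2,6,6-trimethyl-4-(triethylsilyloxy)cyclohex-1-en-1-yl]methanol; 14 (5E)-7-(tert-butyldiphenylsilyloxy)-5-methylhept-5-enoic acid
Product: 15 [(4R)-2,6,6-trimethyl-4-(triethylsilyloxy)cyclohex-1-en-1-yl]methyl (5E)-7-(tert-butyldiphenylsilyloxy)-5-methylhept-5-enoate
Conditions: DCC, DMAP (0.1 equiv), CH2Cl2, 0 °C → rt
Reagents that add atoms: none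
Why: Steglich esterification joins the two fragments under neutral conditions.

Step 10
Reactants: 15 [(4R)-2,6,6-trimethyl-4-(triethylsilyloxy)cyclohex-1-en-1-yl]methyl (5E)-7-(tert-butyldiphenylsilyloxy)-5-methylhept-5-enoate
Product: 19 (2S,5E)-7-(tert-butyldiphenylsilyloxy)-2-[(1S,5S)-5-hydroxy-1,3,3-trimethyl-2-methylidenecyclohexyl]-5-methylhept-5-enoic acid, via Z(O) lithium enolate 16 (not isolated), via silyl ketene acetal 17 (not isolated), via trimethylsilyl ester 18 (not isolated)
Conditions: LiN(i-Pr)2, THF/DMPU (4:1), −78 °C; Me3SiCl, Et3N; −78 → 65 °C; then AcOH/THF/H2O (3:1:1), rt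
Reagents that add atoms: none
Why: Ireland–Claisen rearrangement: the Z-silyl ketene acetal should shift through a chair transition state on the ring face anti to the pseudo-equatorial C2 silyloxy group (sets C10, as in additions to 5-substituted cyclohexenes) with H9 anti to the C10 methyl (sets C9), forming C9–C10 and the exocyclic C5=C6 alkene, and the weak-acid work-up should cleave the silyl ester and the triethylsilyl ether without lactonising the unsaturated acid.

Step 11
Reactants: 19 (2S,5E)-7-(tert-butyldiphenylsilyloxy)-2-[(1S,5S)-5-hydroxy-1,3,3-trimethyl-2-methylidenecyclohexyl]-5-methylhept-5-enoic acid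
Product: 20 (3S,6E)-8-(tert-butyldiphenylsilyloxy)-3-[(1S,5S)-5-hydroxy-1,3,3-trimethyl-2-methylidenecyclohexyl]-6-methyloct-6-en-2-one
Conditions: MeLi (4 equiv), THF, 0 °C → rt; inverse quench into aq. NH4Cl
Reagents that add atoms: methyllithium, [Li]C
Why: Methyllithium adds to the lithium carboxylate to give a gem-diolate that releases the methyl ketone only on work-up (ketone synthesis from an acid), and C9 next to the quaternary C10 should not epimerise.

Step 12
Reactants: 20 (3S,6E)-8-(tert-butyldiphenylsilyloxy)-3-[(1S,5S)-5-hydroxy-1,3,3-trimethyl-2-methylidenecyclohexyl]-6-methyloct-6-en-2-one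
Product: 21 (1S,3S)-3-[(3S,6E)-1-bromo-8-(tert-butyldiphenylsilyloxy)-2,6-dimethylocta-1,6-dien-3-yl]-3,5,5-trimethyl-4-methylidenecyclohexan-1-ol (1E/1Z mixture)
Conditions: Ph3P(CH2Br)Br (4 equiv), NaN(SiMe3)2 (3.9 equiv), THF, −78 °C → rt
Reagents that add atoms: (bromomethyl)triphenylphosphonium bromide, BrC[P+](c1ccccc1)(c1ccccc1)c1ccccc1.[Br-]
Why: Wittig bromomethylenation of the methyl ketone adds C7; the E/Z ratio does not matter because both isomers give the same vinyl radical, and the free hydroxyl only consumes extra ylide.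

Step 13
Reactants: 21 (1S,3S)-3-[(3S,6E)-1-bromo-8-(tert-butyldiphenylsilyloxy)-2,6-dimethylocta-1,6-dien-3-yl]-3,5,5-trimethyl-4-methylidenecyclohexan-1-ol (1E/1Z mixture)
Product: 22 (3S)-3-[(3S,6E)-1-bromo-8-(tert-butyldiphenylsilyloxy)-2,6-dimethylocta-1,6-dien-3-yl]-3,5,5-trimethyl-4-methylidenecyclohexan-1-one (1E/1Z mixture)
Conditions: Dess–Martin periodinane, NaHCO3, CH2Cl2, rt
Reagents that add atoms: none
Why: Dess–Martin oxidation makes C2 sp2 so that ring A carries no axial oxygen syn to the C4 and C10 methyls when the ring fusion is set in the next step; an axial C2 silyloxy group would favour the cis-fused conformer of the C5 radical.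

Step 14
Reactants: 22 (3S)-3-[(3S,6E)-1-bromo-8-(tert-butyldiphenylsilyloxy)-2,6-dimethylocta-1,6-dien-3-yl]-3,5,5-trimethyl-4-methylidenecyclohexan-1-one (1E/1Z mixture)
Product: 23 (5R,9R,10R)-15-(tert-butyldiphenylsilyloxy)labda-7,13E-dien-2-one
Conditions: Bu3SnH (1.3 equiv) and AIBN (0.2 equiv) added over 6 h by syringe pump, benzene (0.01 M), 80 °C
Reagents that add atoms: none
Why: Bu3Sn• abstracts bromine from either geometric isomer to give a bent σ-vinyl radical at C7 that inverts faster than it reacts, so both isomers funnel through the form whose radical lobe is cis to C9; this adds to the unsubstituted C6 terminus of the exocyclic C5=C6 alkene, and the tertiary C5 radical then takes hydrogen from Bu3SnH. The closest known reaction type is the tin-hydride cyclisation of vinyl and aryl radicals onto methylenecycloalkanes. Ring B closes in the 6-endo-trig mode, because the 5-exo mode would have to build a quaternary C5 between quaternary C4 and C10, and any such primary radical would relay by the homoallyl/cyclopropylcarbinyl shift to the same tertiary C5 radical. The new stereocentre C5 should be set by hydrogen transfer to the face anti to the axial C10 methyl (trans ring fusion, 5R). The step needs ring closure to outrun direct reduction and 1,5-hydrogen transfer from the allylic C12–H or from C1–H; slow stannane addition at high dilution and the fast addition of an sp2 radical to a 1,1-disubstituted alkene terminus are relied on for this.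

Step 15
Reactants: 23 (5R,9R,10R)-15-(tert-butyldiphenylsilyloxy)labda-7,13E-dien-2-one
Product: 24 (2S,5R,9R,10R)-15-(tert-butyldiphenylsilyloxy)labda-7,13E-dien-2-ol
Conditions: LiBH(s-Bu)3, THF, −78 °C; NaOH, H2O2, 0 °C
Reagents that add atoms: none
Why: Substrate-controlled ketone reduction: the bulky hydride should attack equatorially, from the face opposite the two syn-axial methyls on C4 and C10, giving the axial 2S alcohol.

Step 16
Reactants: 24 (2S,5R,9R,10R)-15-(tert-butyldiphenylsilyloxy)labda-7,13E-dien-2-ol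
Product: 25 (2S,5R,9R,10R)-labda-7,13E-diene-2,15-diol
Conditions: Bu4NF, THF, rt
Reagents that add atoms: none
Why: Fluoride-mediated cleavage of the silyl ether frees the primary allylic alcohol.

Step 17
Reactants: 25 (2S,5R,9R,10R)-labda-7,13E-diene-2,15-diol
Product: 26 (2S,5R,9R,10R)-labda-7,13E-diene-2,15-diyl diacetate
Conditions: Ac2O, DMAP, pyridine, rt → 40 °C
Reagents that add atoms: acetic anhydride, CC(=O)OC(C)=O
Why: DMAP-catalysed acylation should acetylate both the primary allylic and the hindered axial secondary alcohol without touching any stereocentre.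

**Compound list**

1 | (4R,6R)-4-hydroxy-2,2,6-trimethylcyclohexan-1-one (actinol) | O=C1[C@H](C)C[C@@H](O)CC1(C)C | starting material
2 | (4R,6R)-2,2,6-trimethyl-4-(triethylsilyloxy)cyclohexan-1-one | O=C1[C@H](C)C[C@@H](O[Si](CC)(CC)CC)CC1(C)C | intermediate
3 | lithium (4R)-2,6,6-trimethyl-4-(triethylsilyloxy)cyclohex-1-en-1-olate | [Li]OC1=C(C)C[C@@H](O[Si](CC)(CC)CC)CC1(C)C | intermediate
4 | (4R)-2,6,6-trimethyl-4-(triethylsilyloxy)cyclohex-1-en-1-yl trifluoromethanesulfonate | FC(F)(F)S(=O)(=O)OC1=C(C)C[C@@H](O[Si](CC)(CC)CC)CC1(C)C | intermediate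
5 | methyl (4R)-2,6,6-trimethyl-4-(triethylsilyloxy)cyclohex-1-ene-1-carboxylate | COC(=O)C1=C(C)C[C@@H](O[Si](CC)(CC)CC)CC1(C)C | intermediate
6 | [(4R)-2,6,6-trimethyl-4-(triethylsilyloxy)cyclohex-1-en-1-yl]methanol (fragment A) | OCC1=C(C)C[C@@H](O[Si](CC)(CC)CC)CC1(C)C | intermediate
7 | hex-1-en-5-yne | C#CCCC=C | starting material
8 | dimethyl[(1E)-2-methylhexa-1,5-dien-1-yl]alane | C[Al](C)/C=C(\C)CCC=C | intermediate
9 | lithium butyl(dimethyl)[(1E)-2-methylhexa-1,5-dien-1-yl]alanate | [Li+].CCCC[Al-](C)(C)/C=C(\C)CCC=C | intermediate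
10 | (2E)-3-methylhepta-2,6-dien-1-ol | OC/C=C(\C)CCC=C | intermediate
11 | tert-butyl{[(2E)-3-methylhepta-2,6-dien-1-yl]oxy}diphenylsilane | CC(C)(C)[Si](c1ccccc1)(c1ccccc1)OC/C=C(\C)CCC=C | intermediate
12 | 9-[(5E)-7-(tert-butyldiphenylsilyloxy)-5-methylhept-5-en-1-yl]-9-borabicyclo[3.3.1]nonane | CC(C)(C)[Si](c1ccccc1)(c1ccccc1)OC/C=C(\C)CCCCB1C2CCCC1CCC2 | intermediate
13 | (5E)-7-(tert-butyldiphenylsilyloxy)-5-methylhept-5-en-1-ol | CC(C)(C)[Si](c1ccccc1)(c1ccccc1)OC/C=C(\C)CCCCO | intermediate
14 | (5E)-7-(tert-butyldiphenylsilyloxy)-5-methylhept-5-enoic acid (fragment B) | CC(C)(C)[Si](c1ccccc1)(c1ccccc1)OC/C=C(\C)CCCC(O)=O | intermediate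
15 | [(4R)-2,6,6-trimethyl-4-(triethylsilyloxy)cyclohex-1-en-1-yl]methyl (5E)-7-(tert-butyldiphenylsilyloxy)-5-methylhept-5-enoate | CC(C)(C)[Si](c1ccccc1)(c1ccccc1)OC/C=C(\C)CCCC(=O)OCC1=C(C)C[C@@H](O[Si](CC)(CC)CC)CC1(C)C | intermediate
16 | Z(O) lithium enolate of 15 (enolate oxygen cis to the C11 chain) | CC(C)(C)[Si](c1ccccc1)(c1ccccc1)OC/C=C(\C)CC/C=C(\O[Li])OCC1=C(C)C[C@@H](O[Si](CC)(CC)CC)CC1(C)C | intermediate
17 | Z-trimethylsilyl ketene acetal of 15 | CC(C)(C)[Si](c1ccccc1)(c1ccccc1)OC/C=C(\C)CC/C=C(\O[Si](C)(C)C)OCC1=C(C)C[C@@H](O[Si](CC)(CC)CC)CC1(C)C | intermediate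
18 | trimethylsilyl (2S,5E)-7-(tert-butyldiphenylsilyloxy)-5-methyl-2-[(1S,5S)-1,3,3-trimethyl-2-methylidene-5-(triethylsilyloxy)cyclohexyl]hept-5-enoate | CC(C)(C)[Si](c1ccccc1)(c1ccccc1)OC/C=C(\C)CC[C@H](C(=O)O[Si](C)(C)C)[C@]1(C)C[C@@H](O[Si](CC)(CC)CC)CC(C)(C)C1=C | intermediate
19 | (2S,5E)-7-(tert-butyldiphenylsilyloxy)-2-[(1S,5S)-5-hydroxy-1,3,3-trimethyl-2-methylidenecyclohexyl]-5-methylhept-5-enoic acid | CC(C)(C)[Si](c1ccccc1)(c1ccccc1)OC/C=C(\C)CC[C@H](C(O)=O)[C@]1(C)C[C@@H](O)CC(C)(C)C1=C | intermediate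
20 | (3S,6E)-8-(tert-butyldiphenylsilyloxy)-3-[(1S,5S)-5-hydroxy-1,3,3-trimethyl-2-methylidenecyclohexyl]-6-methyloct-6-en-2-one | CC(C)(C)[Si](c1ccccc1)(c1ccccc1)OC/C=C(\C)CC[C@H](C(C)=O)[C@]1(C)C[C@@H](O)CC(C)(C)C1=C | intermediate
21 | (1S,3S)-3-[(3S,6E)-1-bromo-8-(tert-butyldiphenylsilyloxy)-2,6-dimethylocta-1,6-dien-3-yl]-3,5,5-trimethyl-4-methylidenecyclohexan-1-ol, 1E/1Z mixture | CC(C)(C)[Si](c1ccccc1)(c1ccccc1)OC/C=C(\C)CC[C@H](C(C)=CBr)[C@]1(C)C[C@@H](O)CC(C)(C)C1=C | intermediate
22 | (3S)-3-[(3S,6E)-1-bromo-8-(tert-butyldiphenylsilyloxy)-2,6-dimethylocta-1,6-dien-3-yl]-3,5,5-trimethyl-4-methylidenecyclohexan-1-one, 1E/1Z mixture | CC(C)(C)[Si](c1ccccc1)(c1ccccc1)OC/C=C(\C)CC[C@H](C(C)=CBr)[C@]1(C)CC(=O)CC(C)(C)C1=C | intermediate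
23 | (5R,9R,10R)-15-(tert-butyldiphenylsilyloxy)labda-7,13E-dien-2-one | CC(C)(C)[Si](c1ccccc1)(c1ccccc1)OC/C=C(\C)CC[C@@H]1C(C)=CC[C@@H]2C(C)(C)CC(=O)C[C@@]12C | intermediate
24 | (2S,5R,9R,10R)-15-(tert-butyldiphenylsilyloxy)labda-7,13E-dien-2-ol | CC(C)(C)[Si](c1ccccc1)(c1ccccc1)OC/C=C(\C)CC[C@@H]1C(C)=CC[C@@H]2C(C)(C)C[C@H](O)C[C@@]12C | intermediate
25 | (2S,5R,9R,10R)-labda-7,13E-diene-2,15-diol | OC/C=C(\C)CC[C@@H]1C(C)=CC[C@@H]2C(C)(C)C[C@H](O)C[C@@]12C | intermediate
26 | (2S,5R,9R,10R)-labda-7,13E-diene-2,15-diyl diacetate | CC(=O)OC/C=C(\C)CC[C@@H]1C(C)=CC[C@@H]2C(C)(C)C[C@H](OC(C)=O)C[C@@]12C | target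

**Count**

Total steps: 17. Longest linear sequence: 13 steps (steps 1–4 then 9–17 from 1; equally steps 5–17 from 7).

**Steps most likely to fail**

Step 14. What may go wrong: hydrogen transfer to the vinyl radical before ring closure (from the stannane, or by 1,5-shift from the allylic C12–H), and loss of facial selectivity in the hydrogen transfer to the C5 radical. The fallback sets out from 20 and comes back at 23; it closes the same C6–C7 bond with a slower-abstracting α-keto alkyl radical and adds C17 afterwards. Double silylation of 20 (LiN(SiMe3)2, Me3SiCl, −78 °C) should give the kinetic trimethylsilyl enol ether of the methyl ketone with the C2 oxygen also silylated F1. NBS at −78 °C and a dilute acid work-up give the hydroxy bromomethyl ketone F2, and Dess–Martin oxidation gives the C2-keto bromomethyl ketone F3. Bu3SnH/AIBN at high dilution should close ring B by 6-endo cyclisation of the C7 radical onto C6, with hydrogen transfer at C5 as in the main route, to give the trans-fused 17-nor-2,8-dione F4. Kinetic deprotonation at the unhindered C7 methylene (LiN(i-Pr)2, 1 equiv, −78 °C; C1 and C3 are neopentylic) and PhNTf2 give the C7-ene enol triflate F5. Negishi coupling with MeZnCl and Pd(PPh3)4 then gives 23.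

Step 10. What may go wrong: incomplete control of enolate geometry or leakage through a boat transition state, giving the C9 epimer, and decomposition of the silyl ketene acetal before the hindered shift. The fallback sets out from 15 and comes back at 20; it uses a decarboxylative Carroll rearrangement in which C9 is corrected afterwards by equilibration. The enolate 16 is C-acetylated with acetyl chloride to the β-keto ester F6. Heating in xylene at 140 °C should induce the [3,3] shift of its enol to the β-keto acid F7, which loses CO2 to the methyl ketone as a C9 epimer mixture that is still triethylsilylated F8. AcOH/THF/H2O removes the silyl group to give 20 and its C9 epimer F9; these are separated, and F9 is re-equilibrated with DBU and recycled.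

Step 12. What may go wrong: slow olefination of the hindered ketone, with competing enolisation (epimerisation at C9) and decomposition of the ylide. The fallback sets out from 19 and comes back at 23; the halo-alkene is made by carbometalation instead of olefination. LiAlH4 reduces 19 to the diol F10. TEMPO/PhI(OAc)2 in CH2Cl2 should oxidise only the primary alcohol to the hydroxy aldehyde F11. Ohira–Bestmann homologation (dimethyl (1-diazo-2-oxopropyl)phosphonate, K2CO3, MeOH) gives the terminal alkyne F12. Zirconium-catalysed carboalumination (Me3Al, Cp2ZrCl2) and iodinolysis give the E-iodoalkene F13, whose geometry is tolerated because the vinyl radical inverts. Dess–Martin oxidation gives the keto iodoalkene F14, and Bu3SnH/AIBN cyclisation as in step 14 gives 23.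

**Further compounds**

F1 | step 14 | trimethylsilyl enol ether of 20 at the methyl ketone with the C2 oxygen also trimethylsilylated | CC(C)(C)[Si](c1ccccc1)(c1ccccc1)OC/C=C(\C)CC[C@H](C(=C)O[Si](C)(C)C)[C@]1(C)C[C@@H](O[Si](C)(C)C)CC(C)(C)C1=C
F2 | step 14 | hydroxy bromomethyl ketone (20 brominated at the ketone methyl) | CC(C)(C)[Si](c1ccccc1)(c1ccccc1)OC/C=C(\C)CC[C@H](C(=O)CBr)[C@]1(C)C[C@@H](O)CC(C)(C)C1=C
F3 | step 14 | C2-keto bromomethyl ketone | CC(C)(C)[Si](c1ccccc1)(c1ccccc1)OC/C=C(\C)CC[C@H](C(=O)CBr)[C@]1(C)CC(=O)CC(C)(C)C1=C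
F4 | step 14 | trans-fused 15-(tert-butyldiphenylsilyloxy)-17-norlabd-13E-ene-2,8-dione (same spatial arrangement at C5, C9 and C10 as 23) | CC(C)(C)[Si](c1ccccc1)(c1ccccc1)OC/C=C(\C)CC[C@@H]1C(=O)CC[C@@H]2C(C)(C)CC(=O)C[C@@]12C
F5 | step 14 | C8 enol triflate of F4 with the C7=C8 double bond | CC(C)(C)[Si](c1ccccc1)(c1ccccc1)OC/C=C(\C)CC[C@@H]1C(OS(=O)(=O)C(F)(F)F)=CC[C@@H]2C(C)(C)CC(=O)C[C@@]12C
F6 | step 10 | 2-acetyl derivative of ester 15 (β-keto ester, C9 unassigned) | CC(C)(C)[Si](c1ccccc1)(c1ccccc1)OC/C=C(\C)CCC(C(C)=O)C(=O)OCC1=C(C)C[C@@H](O[Si](CC)(CC)CC)CC1(C)C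
F7 | step 10 | β-keto acid from the Carroll shift (C9 unassigned) | CC(C)(C)[Si](c1ccccc1)(c1ccccc1)OC/C=C(\C)CCC(C(C)=O)(C(O)=O)[C@]1(C)C[C@@H](O[Si](CC)(CC)CC)CC(C)(C)C1=C
F8 | step 10 | triethylsilyl ether of 20 as a mixture of C9 epimers | CC(C)(C)[Si](c1ccccc1)(c1ccccc1)OC/C=C(\C)CCC(C(C)=O)[C@]1(C)C[C@@H](O[Si](CC)(CC)CC)CC(C)(C)C1=C
F9 | step 10 | C9 epimer of 20 | CC(C)(C)[Si](c1ccccc1)(c1ccccc1)OC/C=C(\C)CC[C@@H](C(C)=O)[C@]1(C)C[C@@H](O)CC(C)(C)C1=C
F10 | step 12 | diol from reduction of the acid 19 | CC(C)(C)[Si](c1ccccc1)(c1ccccc1)OC/C=C(\C)CC[C@H](CO)[C@]1(C)C[C@@H](O)CC(C)(C)C1=C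
F11 | step 12 | hydroxy aldehyde (C8 aldehyde) | CC(C)(C)[Si](c1ccccc1)(c1ccccc1)OC/C=C(\C)CC[C@H](C=O)[C@]1(C)C[C@@H](O)CC(C)(C)C1=C
F12 | step 12 | hydroxy terminal alkyne (C8≡C7) | CC(C)(C)[Si](c1ccccc1)(c1ccccc1)OC/C=C(\C)CC[C@H](C#C)[C@]1(C)C[C@@H](O)CC(C)(C)C1=C
F13 | step 12 | hydroxy E-iodoalkene (iodo analogue of 21, single isomer) | CC(C)(C)[Si](c1ccccc1)(c1ccccc1)OC/C=C(\C)CC[C@H](/C(C)=C/I)[C@]1(C)C[C@@H](O)CC(C)(C)C1=C
F14 | step 12 | keto E-iodoalkene (iodo analogue of 22, single isomer) | CC(C)(C)[Si](c1ccccc1)(c1ccccc1)OC/C=C(\C)CC[C@H](/C(C)=C/I)[C@]1(C)CC(=O)CC(C)(C)C1=C
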